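**Plan**

- Retrosynthetic cuts, in order: the two ring A MOM ethers; the ring B C3–CHO bond; ring B at C5–C6 (aldol) and C1–C2 (C-acylation), back to a ring A benzyl acetoacetate and diketene; the benzylic C–O bond, back to a ring A benzylic bromide and acetoacetate; the C–Br bond, back to the C6 methyl of atraric acid.
- Enabling feature: ring B is an orsellinate. C1, C6 and the C6 methyl are an acetoacetate unit (its ester carbon sits on C1), and C2 to C5 are an acetoacetyl unit, so ring B can be grown on an unhindered benzylic ester that is already in place.
- Forward: ring A is MOM-protected, then brominated at the C6 methyl through its lateral lithio dienolate (a radical bromination would have to tell apart two methyl groups and an electron-rich ring position). The bromide is esterified by carboxylate displacement, so the benzylic alcohol, which would lactonise to a phthalide, is never set free. Ring B then forms in one pot, is formylated at C3, and the MOM groups are removed.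
- Stereochemistry: the target has no stereocentre. The control problems are regiochemical: C6 versus C3 methyl of ring A (conjugation with the ester), C3 versus C5 of ring B (two flanking phenoxides), ring B versus ring A in the formylation (free versus protected phenols).

Key step: step 4

Remark: ring A is the methyl ester ring and ring B the formylated ring, each numbered C1 (carboxyl-bearing carbon) to C6; lithium acetoacetate, stabilised diketene and orsellinic acid are taken as purchasable.

**Route**

Step 1
Reactants: 1 atraric acid (methyl 2,4-dihydroxy-3,6-dimethylbenzoate)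
Product: 3 methyl 2,4-bis(methoxymethoxy)-3,6-dimethylbenzoate, via disodium bis-phenoxide 2 (not isolated)
Conditions: NaH (2.4 equiv), DMF, 0 °C; MOMCl (2.4 equiv), 0 °C to rt
Reagents that add atoms: chloromethyl methyl ether (MOMCl), COCCl
Why: Williamson-type O-alkylation of the bis-phenoxide, with NaH chosen because the 2-OH is chelated to the ester and hindered; the acetal ethers should tolerate LiN(iPr)2, enolates and NaH and come off in mild acid at the end.

Step 2
Reactants: 3 methyl 2,4-bis(methoxymethoxy)-3,6-dimethylbenzoate
Product: 5 methyl 6-(bromomethyl)-2,4-bis(methoxymethoxy)-3-methylbenzoate, via lithium dienolate 4 (not isolated)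
Conditions: LiN(iPr)2 (1.15 equiv), THF, −78 °C; then cannulated into BrCCl2CCl2Br (1.5 equiv), THF, −78 °C
Reagents that add atoms: 1,2-dibromo-1,1,2,2-tetrachloroethane, ClC(Cl)(Br)C(Cl)(Cl)Br
Why: Lateral (benzylic) lithiation of an o-toluate followed by electrophilic bromination of the dienolate: only the C6 methyl is conjugated to the ester carbonyl and is deprotonated (the C3 methyl is not acidified), bromination at the exocyclic CH2 restores the arene, and inverse addition into excess bromine donor should keep unreacted anion from alkylating the bromide.

Step 3
Reactants: 5 methyl 6-(bromomethyl)-2,4-bis(methoxymethoxy)-3-methylbenzoate; 6 lithium acetoacetate (lithium 3-oxobutanoate, LiO2CCH2C(O)CH3)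
Product: 7 methyl 2,4-bis(methoxymethoxy)-3-methyl-6-[(3-oxobutanoyloxy)methyl]benzoate (ring A benzyl acetoacetate)
Conditions: 6 (1.5 equiv), Bu4NI (0.1 equiv), DMF, 0 °C to rt
Reagents that add atoms: none
Why: SN2 O-alkylation of a carboxylate by a benzylic bromide, which installs the acetoacetate without freeing the benzylic alcohol (a 2-(hydroxymethyl)benzoate would lactonise to the phthalide); the carboxylate is too weak a base to enolise the β-keto ester product, so C-alkylation is not expected.

Step 4
Reactants: 7 ring A benzyl acetoacetate; 8 diketene (4-methylideneoxetan-2-one)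
Product: 11 [2-(methoxycarbonyl)-3,5-bis(methoxymethoxy)-4-methylphenyl]methyl 2,4-dihydroxy-6-methylbenzoate (ring A benzyl orsellinate), via sodium enolate 9 (not isolated), via triketo ester 10 (not isolated)
Conditions: NaH (1.1 equiv), THF, 0 °C; 8 (1.1 equiv), −10 °C to rt; cold 1 M HCl work-up
Reagents that add atoms: none
Why: NaH turns 7 into the sodium enolate 9, whose carbon opens diketene at the acyl carbon (C-acetoacetylation) to give the triacylmethane salt of 10; proton transfer then gives the enolate on the terminal methyl side of the outer ketone (C5), which adds to the acetyl carbonyl (C6) in an intramolecular aldol reaction, and loss of water with enolisation of the C2 and C4 ketones delivers the resorcinol. The closest known reaction type is the one-pot synthesis of orsellinate esters from acetoacetic ester sodium enolates and diketene by C-acylation and aldol condensation. Ring B closes in the 6-(enolendo)-exo-trig mode, which is favoured for enolate cyclisations. No stereocentre results, since the aldol carbinol is lost on aromatisation. The step needs carbon attack on the acetyl ketone rather than Claisen attack on the ester carbonyl (which would expel the ring A alkoxide), O-closure to a 4-pyranone, or the alternative aldol of the acetyl methyl onto the outer ketone; the acetyl and ester carbonyls are tied up in the methine anion so that only the outer ketone enolises towards C5, a ketone is a better acceptor than the ester, the basic medium favours C- over O-cyclisation, and only the aldol path is drained by irreversible aromatisation. The MOM ethers and the hindered methyl ester of ring A are inert to NaH and to stabilised enolates.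

Step 5
Reactants: 11 ring A benzyl orsellinate
Product: 12 [2-(methoxycarbonyl)-3,5-bis(methoxymethoxy)-4-methylphenyl]methyl 3-formyl-2,4-dihydroxy-6-methylbenzoate
Conditions: MgCl2 (3 equiv), Et3N (6 equiv), (CH2O)n (6 equiv), MeCN, reflux; cold 1 M HCl work-up
Reagents that add atoms: paraformaldehyde (as formaldehyde), C=O
Why: Magnesium-mediated ortho-formylation of phenols (Casnati–Skattebøl reaction): only ring B carries free phenols, so ring A is untouched; C3 is ortho to both magnesium phenoxides and favoured by the bond fixation of the 2-OH/ester chelate, whereas C5 is reached from O4 only and is crowded by the C6 methyl, and hydride transfer from the intermediate hydroxymethyl alkoxide to a second formaldehyde gives the aldehyde.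

Step 6
Reactants: 12 ring A bis-MOM benzyl 3-formylorsellinate
Product: 13 [3,5-dihydroxy-2-(methoxycarbonyl)-4-methylphenyl]methyl 3-formyl-2,4-dihydroxy-6-methylbenzoate (target, CNP0122264.0)
Conditions: HCl (1.25 M in MeOH), 0 °C to rt; aqueous work-up
Reagents that add atoms: none
Why: Acid-catalysed acetal exchange (MOM cleavage) in methanol, which carries the formaldehyde unit off as dimethoxymethane so that it cannot hydroxymethylate the resorcinol rings; both 2,6-disubstituted benzoate esters should resist methanolysis at room temperature, and any dimethyl acetal of the chelated aldehyde reverts on aqueous work-up.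

**Compound list**

1 | atraric acid (methyl 2,4-dihydroxy-3,6-dimethylbenzoate) | COC(=O)c1c(C)cc(O)c(C)c1O | starting material
2 | disodium bis-phenoxide of 1 | COC(=O)c1c(C)cc(O[Na])c(C)c1O[Na] | intermediate (not isolated)
3 | methyl 2,4-bis(methoxymethoxy)-3,6-dimethylbenzoate | COC(=O)c1c(C)cc(OCOC)c(C)c1OCOC | intermediate
4 | lithium dienolate of 3: lithium methoxy[2,4-bis(methoxymethoxy)-3-methyl-6-methylidenecyclohexa-2,4-dien-1-ylidene]methanolate | C=C1C=C(OCOC)C(C)=C(OCOC)C1=C(OC)O[Li] | intermediate (not isolated)
5 | methyl 6-(bromomethyl)-2,4-bis(methoxymethoxy)-3-methylbenzoate | COC(=O)c1c(CBr)cc(OCOC)c(C)c1OCOC | intermediate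
6 | lithium acetoacetate (lithium 3-oxobutanoate) | [Li+].CC(=O)CC(=O)[O-] | starting material
7 | methyl 2,4-bis(methoxymethoxy)-3-methyl-6-[(3-oxobutanoyloxy)methyl]benzoate | COC(=O)c1c(COC(=O)CC(C)=O)cc(OCOC)c(C)c1OCOC | intermediate
8 | diketene (4-methylideneoxetan-2-one) | C=C1CC(=O)O1 | starting material
9 | sodium (Z)-enolate of the acetoacetate unit of 7 | COC(=O)c1c(COC(=O)/C=C(/C)O[Na])cc(OCOC)c(C)c1OCOC | intermediate (not isolated)
10 | [2-(methoxycarbonyl)-3,5-bis(methoxymethoxy)-4-methylphenyl]methyl 2-acetyl-3,5-dioxohexanoate (drawn in the keto form; present as its sodium salt, the acidic methine being configurationally undefined) | COC(=O)c1c(COC(=O)C(C(C)=O)C(=O)CC(C)=O)cc(OCOC)c(C)c1OCOC | intermediate (not isolated)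
11 | [2-(methoxycarbonyl)-3,5-bis(methoxymethoxy)-4-methylphenyl]methyl 2,4-dihydroxy-6-methylbenzoate | COC(=O)c1c(COC(=O)c2c(C)cc(O)cc2O)cc(OCOC)c(C)c1OCOC | intermediate
12 | [2-(methoxycarbonyl)-3,5-bis(methoxymethoxy)-4-methylphenyl]methyl 3-formyl-2,4-dihydroxy-6-methylbenzoate | COC(=O)c1c(COC(=O)c2c(C)cc(O)c(C=O)c2O)cc(OCOC)c(C)c1OCOC | intermediate
13 | [3,5-dihydroxy-2-(methoxycarbonyl)-4-methylphenyl]methyl 3-formyl-2,4-dihydroxy-6-methylbenzoate | COC(=O)c1c(COC(=O)c2c(C)cc(O)c(C=O)c2O)cc(O)c(C)c1O | target

**Step count and risks**

Total steps: 6. Longest linear sequence: 6 (from atraric acid).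

Steps most likely to fail:

1. Step 4 (key step). The triketo ester may be diverted by O-cyclisation to a pyranone or by Claisen closure with loss of the ring A alkoxide, and diketene may self-condense before it is C-acylated. Fallback: bring ring B in preformed. Setting out from bromide 5, the carboxylate of commercial orsellinic acid (2,4-dihydroxy-6-methylbenzoic acid; KHCO3, DMF, rt) is O-alkylated selectively at the carboxylate, as in standard benzyl ester formation of phenolic acids. This gives 11 directly and the route resumes at 11; the fallback makes no new compound (F0).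

2. Step 2. The lithio dienolate may couple with the bromide already formed, may be brominated twice after proton exchange, or may condense with the ester of a second molecule. Fallback: oxygenate instead of halogenate and accept the lactone. Setting out from 3, the same dienolate is hydroxylated with 2-(phenylsulfonyl)-3-phenyloxaziridine (THF, −78 °C to rt). The alkoxide closes onto the methyl ester to give 5,7-bis(methoxymethoxy)-6-methyl-2-benzofuran-1(3H)-one F1. Saponification (KOH, aqueous MeOH, rt, evaporation) gives potassium 6-(hydroxymethyl)-2,4-bis(methoxymethoxy)-3-methylbenzoate F2. Alkylation of the carboxylate under neutral conditions (MeI, DMF, 0 °C) gives methyl 6-(hydroxymethyl)-2,4-bis(methoxymethoxy)-3-methylbenzoate F3. This is used at once and acetoacetylated by the acylketene from 2,2,6-trimethyl-4H-1,3-dioxin-4-one (toluene, 110 °C), which comes back to the route at 7.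

3. Step 5. The formylation may be sluggish on the ester-deactivated phenoxide or may show poor positional selectivity between C3 and C5 of ring B. Fallback: deliver the carbon by a sigmatropic shift. Setting out from 11, the unchelated 4-OH is allylated (allyl bromide, K2CO3, acetone, reflux) to [2-(methoxycarbonyl)-3,5-bis(methoxymethoxy)-4-methylphenyl]methyl 2-hydroxy-6-methyl-4-(prop-2-enyloxy)benzoate F4. Aromatic Claisen rearrangement (N,N-diethylaniline, 190 °C), directed to C3 by the bond fixation of the chelated salicylate, gives the 3-allyl-2,4-dihydroxy-6-methylbenzoate F5. Alkene isomerisation (PdCl2(MeCN)2 cat., toluene, 80 °C) gives the 2,4-dihydroxy-6-methyl-3-[(E)-prop-1-enyl]benzoate F6. Lemieux–Johnson cleavage (OsO4 cat., NaIO4, 2,6-lutidine, dioxane/H2O) then gives 12, where the route resumes.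

**Further compounds**

F0 | step 4 | none | none
F1 | step 2 | 5,7-bis(methoxymethoxy)-6-methyl-2-benzofuran-1(3H)-one | O=C1OCc2cc(OCOC)c(C)c(OCOC)c21
F2 | step 2 | potassium 6-(hydroxymethyl)-2,4-bis(methoxymethoxy)-3-methylbenzoate | [K+].[O-]C(=O)c1c(CO)cc(OCOC)c(C)c1OCOC
F3 | step 2 | methyl 6-(hydroxymethyl)-2,4-bis(methoxymethoxy)-3-methylbenzoate | COC(=O)c1c(CO)cc(OCOC)c(C)c1OCOC
F4 | step 5 | [2-(methoxycarbonyl)-3,5-bis(methoxymethoxy)-4-methylphenyl]methyl 2-hydroxy-6-methyl-4-(prop-2-enyloxy)benzoate | COC(=O)c1c(COC(=O)c2c(C)cc(OCC=C)cc2O)cc(OCOC)c(C)c1OCOC
F5 | step 5 | [2-(methoxycarbonyl)-3,5-bis(methoxymethoxy)-4-methylphenyl]methyl 2,4-dihydroxy-6-methyl-3-(prop-2-enyl)benzoate | COC(=O)c1c(COC(=O)c2c(C)cc(O)c(CC=C)c2O)cc(OCOC)c(C)c1OCOC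
F6 | step 5 | [2-(methoxycarbonyl)-3,5-bis(methoxymethoxy)-4-methylphenyl]methyl 2,4-dihydroxy-6-methyl-3-[(E)-prop-1-enyl]benzoate | COC(=O)c1c(COC(=O)c2c(C)cc(O)c(/C=C/C)c2O)cc(OCOC)c(C)c1OCOC
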